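**The task.** Time is what these flasks spend, and here the time between catalyst portions changed from flask to flask while midnight, summer, winter and noon each stopped at 50 h.

| flask | starting material | coupling partner | catalyst | remark | time |
|---|---|---|---|---|---|
| ash | 0.25 M | 0.50 M | 25 mM (in portions, 4) | run made earlier; portions every 2.5 h |  |
| larch | 0.25 M | 0.50 M | 57 mM (in portions, 4) | run made earlier; portions every 2.5 h |  |
| oak | 0.50 M | 0.50 M | 38 mM (in portions, 4) | run made earlier; portions every 2.5 h |  |
| midnight | 0.25 M | 0.500 M | 38 mM (in portions, 4) | the portions of catalyst follow each other after 2.5 h, the first at the start | 50 h |
| summer | 0.25 M | 0.500 M | 38 mM (in portions, 4) | the portions of catalyst follow each other after 4.0 h, the first at the start | 50 h |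
| winter | 0.25 M | 0.500 M | 38 mM (in portions, 4) | the portions of catalyst follow each other after 5.0 h, the first at the start | 50 h |
| noon | 0.25 M | 0.500 M | 38 mM (in portions, 4) | the portions of catalyst follow each other after 8.0 h, the first at the start | 50 h |

- ash (time / h: target / %, starting material / %): 6.00: 13.2, 85.5; 20.0: 55.0, 47.1; 30.0: 69.8, 30.3; 48.0: 83.0, 14.5
- larch (time / h: target / %, starting material / %): 4.00: 16.4, 82.1; 10.0: 51.5, 49.4; 20.0: 79.8, 19.8; 48.0: 97.2, 3.9
- oak (time / h: target / %, starting material / %): 6.00: 18.2, 81.3; 20.0: 60.2, 40.6; 30.0: 70.7, 29.4; 48.0: 79.1, 19.0

(standard deviation of a reading: 1 percentage point)

- "hardly changes" means that all values lie within two and a half points (for a concentration: within two and a half percent of the largest)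

* amount of target at the end, in percent of the starting material charged for midnight, summer, winter, noon, in this order
* how that number moves from the first to the last of them (hardly changes / falls all the way / rises all the way / rises, then falls / falls, then rises)

**Main step.** I began with the main step on its own, its rate proportional to starting material, coupling partner and catalyst, with the whole catalyst charge in at the start and the partner held at its charge. That is a pseudo-first-order decay with one time constant, τ. From the larch reading at 20.0 h, scaled to 38 mM of catalyst and corrected as described below, I read τ = 11.0 h. This picture promised 98.9% target at 50 h.

**Partner thins.** Next I let the partner be used. Its charge is twice that of the starting material, the limiting reagent. The fraction of partner left, divided by the fraction of starting material left, then grows as exp(0.5·t/τ). The promise dropped to 94.6%.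

**Late catalyst.** In this picture the rate follows the catalyst, and a late portion loses its lateness. Once all portions are in, the flask matches one that got the whole charge late by the catalyst lag, the average lateness of the catalyst: half the interval times the number of portions less one. For midnight the lag is 3.75 h, and for noon 12.0 h, still shorter than the run. Replacing t by t minus the lag, I expected 93.5% for midnight and 90.2% for noon.

**The rest.** In the larch run at 20.0 h, target and starting material add up to 99.6%, and the oak run, with its different charge, reads τ = 11.1 h. So I added no further loss.

**The forecast.** It gave 93.2%, 92.5%, 91.9% and 90%, a shape that falls all the way, holding that “only the catalyst time integral to 50 h matters”. My midnight figure lay 0.30 percentage points above it.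

**The result.** Midnight, summer, winter and noon gave 93.1%, 92.3%, 91.8% and 89.8%, so the row falls all the way.

    starting material + coupling partner + catalyst → catalyst + target (k = 0.00130 /M²/s)
    coupling partner → decomposition product (k = 2.20 × 10⁻⁸ /s)

**Why noon.** The half-life 7.8 h of starting material in the main step, reckoned with the whole charges of partner and catalyst there at once, makes τ = 11.2 h, and with the lags this gives 93.2% for midnight and 89.9% for noon. The step to decomposition product made no difference to midnight's target. Noon fell short in part through the partner wearing away in the main step, together with the time allowed: its 89.8% becomes 96.6% with the partner held and 100% at tenfold time.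

All runs were generated by integration from invented constants; scatter was added.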